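## Structural features

The target is a 2-aryl-2,3-dihydro-1-benzofuran. Benzene ring A (C3a, C4, C5, C6, C7, C7a) is fused through the C3a–C7a bond to dihydrofuran ring B (O1, C2, C3), and C2 carries the 3,4-dimethoxyphenyl ring C. C3 bears a hydroxymethyl group, C5 an E-propenoic acid, and C7 a free phenol that sits next to C7a, the carbon bonded to O1. The only stereocentres, C2 (R) and C3 (S), are adjacent and trans. C2 is both benzylic to the electron-rich ring C and an aryl ether carbon, so the C2–O1 bond can ionise under acid; the cinnamic acid alkene rules out late hydrogenation, and the ring A phenol is sensitive to oxidants. The real difficulty is twofold: a 1,2,3,5-tetrasubstituted ring A whose two neighbouring oxygens must differ (ether at C7a, free hydroxyl at C7) while the two methyl ethers of ring C stay intact, and absolute control of the trans C2/C3 pair. The key step uses the C7–OH/C7a–O1 adjacency: C3a, C4, C5 and C6 come from a furan, C7a and C7 from an alkynyl ether hung on the C2 oxygen, and the furan oxygen ends as the C7 hydroxyl, so rings A and B close together.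

## Logic of the disconnections

**31 to 28 and 29.** The C=C bond of the C5 side chain is cut. The acrylic acid is the group least compatible with the hydride, organolithium and strong-base steps, so it is added last. The cut leaves aldehyde 28 and the two-carbon acid donor 29. The forward condensation must give the E acid directly and tolerate a free phenol, a primary alcohol and the C2–O1 bond.

**28 to 27 to 26.** No skeletal bond is cut. The C5 aldehyde goes back to the benzylic alcohol of 27, and both primary hydroxyls go back to the silyl ethers of 26. An aldehyde could not pass the alkynyl ether synthesis, and two identical silyl ethers go on and come off together. The forward oxidation must distinguish the benzylic from the aliphatic primary alcohol and spare the phenol.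

**26 to 23.** The bonds C3a–C7a and C6–C7 are cut, and the C7 oxygen is returned to bridge C3a and C6. Rings A and B both open, and the tetrasubstituted benzene becomes a 2,4-disubstituted furan plus a two-carbon ether. Both stereocentres are untouched. The forward step must place oxygen on C7 only and run mildly enough for a benzylic alkynyl ether to survive.

**23 to 18 and 19.** The O1–C7a bond is cut, because alkynyl ethers are made from an alcohol and 19. This reduces the fragile function to a secondary alcohol. The forward step passes through a potassium alkoxide and n-BuLi, so the protecting groups must neither migrate nor be attacked; this is why 18 carries triisopropylsilyl ethers.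

**18 to 17 to 14 and 15.** The two O–Si bonds are cut, then the bond between furan C4 and its hydroxymethyl carbon (later C5–CH2 of ring A). Keeping a robust bromide through the early steps and installing the one-carbon unit late lets one silylation cover both primary hydroxyls. The forward coupling must work on a β-bromofuran bearing a free 1,3-diol, and the silylation must leave the secondary hydroxyl free.

**14 to 13 to 9 and 10.** The future C2–C3 bond is cut, after the primary alcohol is traced back to an imide carbonyl. One aldol then sets both stereocentres from two achiral partners under auxiliary control. The forward step must be syn-selective with the (R)-auxiliary, because the syn aldol relationship becomes trans once O1 and C3a are tied into ring B, and the reduction must not epimerise the furyl-bearing centre.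

**9 to 6 and 7.** The N–acyl bond is cut to give the free acid and the recoverable auxiliary. The forward acylation must avoid strong base at the acidic methylene.

**6 to 3 to 1 and 2.** The bond between the furylmethylene carbon and the carboxyl carbon is cut; 2 supplies that carbon, which ends as the C3 hydroxymethyl carbon of 31. This leads back to a commercial furan with the 2,4-pattern already in place. The forward homologation must not use acid strong enough to degrade the furan.

## Other disconnections considered

**Alternative 1:** The cut is at the C2–aryl bond, and one stage earlier at the two bonds joining C2 and C3 to an exocyclic carbon; ring A is bought complete as benzofuran A1.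
- **Forward key step:** a copper carbene from a diazoacetic ester (CuOTf, monovalent copper, with a tert-butyl bis(oxazoline) ligand) adds to the C2–C3 double bond of A1 to give the exo cyclopropane ester A2. Opening this donor–acceptor cyclopropane at the C2–CH bond, with capture of the C2 cation by an electron-rich arene anti to the C3 substituent, would give the trans ester A3.
- **In favour:** ring A arrives with both oxygens differentiated and a bromide for a one-step Heck reaction, and the enantioselectivity comes from a catalyst.
- **Against:** A3 carries CH2CO2Et on C3, one carbon more than the target's hydroxymethyl group, so a chain shortening of several steps is unavoidable. Face selectivity in carbene addition to an electron-rich benzofuran is less predictable than an auxiliary aldol. The benzyl ether must be removed at the end without hydrogenating the cinnamate.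
- **Comparison:** on structure it is the better of the two, since the position of the phenol is never in question and the endgame from the bromide is shorter. On mechanism both plans set C2 relative to C3 by substrate control, but the chosen plan fixes both centres in one well-modelled aldol. On step economy the carbon excision cancels the saving, so the two are about equal.

**Alternative 2:** The cut is at O1–C2, with the C3 hydroxymethyl carbon traced to the methylene of the trans-1,2-diarylcyclopropane A4.
- **Forward key step:** Hg(OAc)2 (divalent mercury) attacks the cyclopropane CH2 of A4, the C2–CH2 bond breaks toward the cation stabilised by ring C, and the ortho phenol captures C2 with inversion to give the trans organomercurial A5. Oxidative demercuration would then reveal the hydroxymethyl group.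
- **In favour:** the one-carbon substituent on C3 has the right length from the start, ring closure is stereospecific from a trans cyclopropane, and ring A is again preformed with a bromide.
- **Against:** mercury is used in stoichiometric amount, and the radical demercuration is seldom clean. Both cyclopropane carbons bear electron-rich aryl groups, so the direction of ring opening is not guaranteed. The whole burden of absolute configuration shifts to an enantioselective synthesis of A4, which is harder than an auxiliary aldol.
- **Comparison:** on structure it is the equal of the chosen plan (both oxygens placed without ambiguity) and better in its endgame from the bromide. On mechanism the chosen plan is cleaner and catalytic in metal. On step economy the two are about equal once A4 is counted.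

**Alternative 3:** The cut is at O1–C7a together with the C7–O bond; ring A is a fluoroarene and the stereodiad comes from the same kind of syn aldol, in alcohol A6.
- **Forward key step:** excess t-BuLi deprotonates the hydroxyl of A6 and the position ortho to fluorine, LiF is lost to give the C7a–C7 aryne, the alkoxide adds at C7a to close ring B, and the C7 aryllithium is trapped by a borate ester to give boronate A7. Oxidation of the C–B bond would then give the phenol.
- **In favour:** the arylacetic acid needs no furan homologation, C5 already sits at the aldehyde oxidation level, and one operation forms O1–C7a and functionalises C7.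
- **Against:** excess t-BuLi meets several competing acidic sites (positions ortho to the methoxy groups of ring C, the doubly benzylic C3–H), and the aryne can be intercepted by the base. A silyl ether three atoms from a metal alkoxide may migrate.
- **Comparison:** on step economy it is the better plan, by roughly two to three steps. On structure it is the equal of the chosen plan, since both mechanisms force the two oxygens onto neighbouring carbons. On mechanism the chosen plan is milder: a catalytic, neutral isomerisation against a strongly basic organolithium cascade.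

Key step: step 9

Remark: the primary hydroxyls are carried as triisopropylsilyl ethers (a smaller silyl group three atoms from the potassium alkoxide of step 8 could migrate), and the bromide is exchanged for hydroxymethyl only after the aldol. The skeletons on both sides of the key step are unchanged, and the (1R,2S) centres of 23 map atom for atom onto the (2R,3S) centres of 26.

Assumption: 15 is taken as a commercial reagent.

## Route

Step 1
Reactants: 1 4-bromofuran-2-carbaldehyde; 2 chloroform
Product: 3 (±)-1-(4-bromofuran-2-yl)-2,2,2-trichloroethan-1-ol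
Conditions: CHCl3 (excess), DBU (1 equiv), 0 °C to rt
Reagents that add atoms: none
Why: Base-mediated addition of the trichloromethyl anion to a non-enolisable heteroaryl aldehyde; DBU avoids the Cannizzaro reaction seen with hydroxide. The new carbinol centre is racemic and is removed in step 2.

Step 2
Reactants: 3 (±)-1-(4-bromofuran-2-yl)-2,2,2-trichloroethan-1-ol
Product: 6 2-(4-bromofuran-2-yl)acetic acid, via gem-dichloroepoxide 4 (not isolated), via acyl chloride 5 (not isolated)
Conditions: NaBH4, NaOH, t-BuOH, 55 °C; then 1 M HCl
Reagents that add atoms: sodium hydroxide, [Na+].[OH-]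
Why: Jocic-type reductive homologation: the alkoxide closes to gem-dichloroepoxide 4, hydride opens it at the furfuryl carbon to give acyl chloride 5, and hydroxide converts this to the carboxylate, so the chloroform carbon becomes the carboxyl carbon. The aryl bromide and the furan are inert to borohydride and hydroxide at this temperature.

Step 3
Reactants: 6 2-(4-bromofuran-2-yl)acetic acid; 7 (R)-4-benzyl-1,3-oxazolidin-2-one
Product: 9 (4R)-4-benzyl-3-[2-(4-bromofuran-2-yl)acetyl]-1,3-oxazolidin-2-one, via mixed pivalic anhydride 8 (not isolated)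
Conditions: t-BuCOCl, Et3N, THF, −20 °C; then 7, LiCl, −20 °C to rt
Reagents that add atoms: none
Why: N-Acylation of the oxazolidinone through mixed anhydride 8 with LiCl and Et3N; no strong base meets the acidic furylacetyl methylene, and the pivaloyl group steers attack to the less hindered carbonyl.

Step 4
Reactants: 9 (4R)-4-benzyl-3-[2-(4-bromofuran-2-yl)acetyl]-1,3-oxazolidin-2-one; 10 3,4-dimethoxybenzaldehyde
Product: 13 (4R)-4-benzyl-3-[(2S,3R)-2-(4-bromofuran-2-yl)-3-(3,4-dimethoxyphenyl)-3-hydroxypropanoyl]-1,3-oxazolidin-2-one, via Z boron enolate 11 (not isolated), via boron aldolate 12 (not isolated)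
Conditions: Bu2BOTf, i-Pr2NEt, CH2Cl2, −78 to 0 °C; 10, −78 to 0 °C; then pH 7 buffer, MeOH, 30% H2O2, 0 °C
Reagents that add atoms: none
Why: Evans syn aldol: soft enolisation gives Z boron enolate 11, which reacts with 10 through a closed Zimmerman–Traxler chair on the enolate face away from the benzyl group of the auxiliary, setting the (2S,3R) pair that becomes C3 (S) and C2 (R) of the dihydrobenzofuran. Arylacetyl imides are established substrates, and the buffered peroxide work-up at 0 °C spares the furan.

Step 5
Reactants: 13 (4R)-4-benzyl-3-[(2S,3R)-2-(4-bromofuran-2-yl)-3-(3,4-dimethoxyphenyl)-3-hydroxypropanoyl]-1,3-oxazolidin-2-one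
Product: 14 (1R,2S)-2-(4-bromofuran-2-yl)-1-(3,4-dimethoxyphenyl)propane-1,3-diol
Conditions: LiBH4, MeOH (1 equiv), THF, 0 °C
Reagents that add atoms: none
Why: Reductive cleavage of the imide by LiBH4 at the exocyclic carbonyl releases the auxiliary and the primary alcohol without touching the aryl bromide; low temperature and short contact guard against retro-aldol cleavage and epimerisation of the furyl-bearing centre.

Step 6
Reactants: 14 (1R,2S)-2-(4-bromofuran-2-yl)-1-(3,4-dimethoxyphenyl)propane-1,3-diol; 15 potassium (acetoxymethyl)trifluoroborate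
Product: 17 (1R,2S)-1-(3,4-dimethoxyphenyl)-2-[4-(hydroxymethyl)furan-2-yl]propane-1,3-diol, via acetate 16 (not isolated)
Conditions: 15 (1.5 equiv), Pd(dba)2 (5 mol%), RuPhos (10 mol%), Na2CO3, 1,4-dioxane/H2O 10:1, 90 °C
Reagents that add atoms: none
Why: Suzuki–Miyaura hydroxymethylation: oxidative addition of the furyl bromide to zerovalent palladium, transmetalation of the acetoxymethyl group and reductive elimination give acetate 16, which the aqueous carbonate saponifies in the same flask. Placing this step after the aldol lets one silylation cover both primary hydroxyls.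

Step 7
Reactants: 17 (1R,2S)-1-(3,4-dimethoxyphenyl)-2-[4-(hydroxymethyl)furan-2-yl]propane-1,3-diol
Product: 18 (1R,2S)-1-(3,4-dimethoxyphenyl)-3-[(triisopropylsilyl)oxy]-2-(4-{[(triisopropylsilyl)oxy]methyl}furan-2-yl)propan-1-ol
Conditions: i-Pr3SiCl (2.2 equiv), imidazole, DMF, 0 °C to rt
Reagents that add atoms: triisopropylsilyl chloride, CC(C)[Si](Cl)(C(C)C)C(C)C
Why: Silylation with the bulky chlorosilane is selective for the two primary hydroxyls; the β-branched secondary benzylic hydroxyl stays free for step 8. Triisopropylsilyl is chosen because it resists migration to a neighbouring alkoxide.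

Step 8
Reactants: 18 (1R,2S)-1-(3,4-dimethoxyphenyl)-3-[(triisopropylsilyl)oxy]-2-(4-{[(triisopropylsilyl)oxy]methyl}furan-2-yl)propan-1-ol; 19 trichloroethylene
Product: 23 2-[(1R,2S)-1-(3,4-dimethoxyphenyl)-1-(ethynyloxy)-3-[(triisopropylsilyl)oxy]propan-2-yl]-4-{[(triisopropylsilyl)oxy]methyl}furan, via dichlorovinyl ether 20 (not isolated), via chloroethynyl ether 21 (not isolated), via lithium acetylide 22 (not isolated)
Conditions: KH, THF, 0 °C; 19, −50 °C to rt; then n-BuLi (2.5 equiv), −78 to −40 °C; MeOH, −78 °C
Reagents that add atoms: none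
Why: Alkynyl ether synthesis from an alcohol and trichloroethylene: the potassium alkoxide adds to dichloroacetylene formed in situ to give 20, n-BuLi eliminates HCl to 21 and exchanges the remaining chlorine to give acetylide 22, and methanol protonates it. The carbinol configuration is untouched because its C–O bond is never broken; the method is established for hindered secondary alcohols, benzylic ones included.

Step 9
Reactants: 23 2-[(1R,2S)-1-(3,4-dimethoxyphenyl)-1-(ethynyloxy)-3-[(triisopropylsilyl)oxy]propan-2-yl]-4-{[(triisopropylsilyl)oxy]methyl}furan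
Product: 26 (2R,3S)-2-(3,4-dimethoxyphenyl)-3,5-bis{[(triisopropylsilyl)oxy]methyl}-2,3-dihydro-1-benzofuran-7-ol, via oxepine 24 (not isolated), via arene oxide 25 (not isolated)
Conditions: Ph3PAuNTf2 (3 mol%), 4 Å molecular sieves, CH2Cl2 (0.02 M), −20 °C to rt
Reagents that add atoms: none
Why: Ph3PAuNTf2 (monovalent gold) coordinates the polarised alkynyl ether of 23, and the furan C2–C3 double bond attacks the oxygen-bearing alkyne carbon in a 5-exo-dig closure that forms C3a–C7a and ring B, giving a catalyst-bound cyclopropyl gold carbene that opens to a dienone carbene. The liberated carbonyl oxygen adds to the carbene carbon, releasing the catalyst and oxepine 24, whose disrotatory six-electron electrocyclisation forms C6–C7 and closes ring A as arene oxide 25. Epoxide opening toward the cation that O1 stabilises through C7a leaves the oxygen on C7, and loss of the C7 proton gives phenol 26. The closest known reaction type is the gold-catalysed furan–yne phenol synthesis, which is established for furans tethered through alkynyl ethers and ynamides. No stereocentre is created; C2 and C3 come unchanged from the aldol and no bond to either is broken. The selectivity required is regiochemical (hydroxyl on C7 only); it is secured by connectivity, since the furan oxygen can bridge only C6 and the former terminal alkyne carbon, and by the O1 donor that biases the arene oxide opening. The competing 6-exo attack by furan C3 is disfavoured by the polarisation of the ynol ether toward ipso attack and by the compact, doubly substituted tether. Low temperature and high dilution are chosen so that cyclisation outruns retro-ene loss of ketene, ionisation of the benzylic C–O bond and addition of product phenol to unreacted 23.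

Step 10
Reactants: 26 (2R,3S)-2-(3,4-dimethoxyphenyl)-3,5-bis{[(triisopropylsilyl)oxy]methyl}-2,3-dihydro-1-benzofuran-7-ol
Product: 27 (2R,3S)-2-(3,4-dimethoxyphenyl)-3,5-bis(hydroxymethyl)-2,3-dihydro-1-benzofuran-7-ol
Conditions: TBAF (3 equiv), AcOH (3 equiv), THF, rt
Reagents that add atoms: none
Why: Fluoride cleavage of both primary silyl ethers; acetic acid buffering keeps the phenoxide concentration low and avoids base-induced side reactions.

Step 11
Reactants: 27 (2R,3S)-2-(3,4-dimethoxyphenyl)-3,5-bis(hydroxymethyl)-2,3-dihydro-1-benzofuran-7-ol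
Product: 28 (2R,3S)-2-(3,4-dimethoxyphenyl)-7-hydroxy-3-(hydroxymethyl)-2,3-dihydro-1-benzofuran-5-carbaldehyde
Conditions: activated MnO2 (10 equiv), acetone, rt
Reagents that add atoms: none
Why: Activated MnO2 oxidises benzylic alcohols far faster than saturated primary alcohols, so only the C5 hydroxymethyl group is converted; the phenol is meta to the reacting carbon and cannot form a quinone methide.

Step 12
Reactants: 28 (2R,3S)-2-(3,4-dimethoxyphenyl)-7-hydroxy-3-(hydroxymethyl)-2,3-dihydro-1-benzofuran-5-carbaldehyde; 29 malonic acid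
Product: 31 (2E)-3-[(2R,3S)-2-(3,4-dimethoxyphenyl)-7-hydroxy-3-(hydroxymethyl)-2,3-dihydro-1-benzofuran-5-yl]prop-2-enoic acid, via arylidenemalonic acid 30 (not isolated)
Conditions: 29 (3 equiv), pyridine, piperidine (cat.), 80 °C; then 1 M HCl
Reagents that add atoms: none
Why: Knoevenagel–Doebner condensation: the piperidine-derived iminium condenses with malonic acid to 30, which decarboxylates in hot pyridine to the thermodynamically preferred E cinnamic acid. Free phenols and alcohols are tolerated, as in the classical preparation of hydroxycinnamic acids.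

## Compound list

1 | 4-bromofuran-2-carbaldehyde | O=Cc1cc(Br)co1 | starting material
2 | chloroform | ClC(Cl)Cl | starting material
3 | (±)-1-(4-bromofuran-2-yl)-2,2,2-trichloroethan-1-ol | OC(c1cc(Br)co1)C(Cl)(Cl)Cl | intermediate
4 | (±)-3-(4-bromofuran-2-yl)-2,2-dichlorooxirane | ClC1(Cl)OC1c1cc(Br)co1 | intermediate (not isolated)
5 | 2-(4-bromofuran-2-yl)acetyl chloride | O=C(Cl)Cc1cc(Br)co1 | intermediate (not isolated)
6 | 2-(4-bromofuran-2-yl)acetic acid | OC(=O)Cc1cc(Br)co1 | intermediate
7 | (R)-4-benzyl-1,3-oxazolidin-2-one | O=C1N[C@H](Cc2ccccc2)CO1 | starting material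
8 | 2-(4-bromofuran-2-yl)acetic pivalic anhydride | CC(C)(C)C(=O)OC(=O)Cc1cc(Br)co1 | intermediate (not isolated)
9 | (4R)-4-benzyl-3-[2-(4-bromofuran-2-yl)acetyl]-1,3-oxazolidin-2-one | O=C(Cc1cc(Br)co1)N1[C@H](Cc2ccccc2)COC1=O | intermediate
10 | 3,4-dimethoxybenzaldehyde | COc1ccc(C=O)cc1OC | starting material
11 | (4R)-4-benzyl-3-[(Z)-2-(4-bromofuran-2-yl)-1-[(dibutylboranyl)oxy]ethenyl]-1,3-oxazolidin-2-one | CCCCB(CCCC)O/C(=C\c1cc(Br)co1)N1[C@H](Cc2ccccc2)COC1=O | intermediate (not isolated)
12 | O-dibutylboranyl ether of 13 at the (3R) carbinol oxygen | COc1ccc([C@H](OB(CCCC)CCCC)[C@H](C(=O)N2[C@H](Cc3ccccc3)COC2=O)c2cc(Br)co2)cc1OC | intermediate (not isolated)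
13 | (4R)-4-benzyl-3-[(2S,3R)-2-(4-bromofuran-2-yl)-3-(3,4-dimethoxyphenyl)-3-hydroxypropanoyl]-1,3-oxazolidin-2-one | COc1ccc([C@H](O)[C@H](C(=O)N2[C@H](Cc3ccccc3)COC2=O)c2cc(Br)co2)cc1OC | intermediate
14 | (1R,2S)-2-(4-bromofuran-2-yl)-1-(3,4-dimethoxyphenyl)propane-1,3-diol | COc1ccc([C@H](O)[C@H](CO)c2cc(Br)co2)cc1OC | intermediate
15 | potassium (acetoxymethyl)trifluoroborate | CC(=O)OC[B-](F)(F)F.[K+] | starting material
16 | {5-[(1R,2S)-1-(3,4-dimethoxyphenyl)-1,3-dihydroxypropan-2-yl]furan-3-yl}methyl acetate | COc1ccc([C@H](O)[C@H](CO)c2cc(COC(C)=O)co2)cc1OC | intermediate (not isolated)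
17 | (1R,2S)-1-(3,4-dimethoxyphenyl)-2-[4-(hydroxymethyl)furan-2-yl]propane-1,3-diol | COc1ccc([C@H](O)[C@H](CO)c2cc(CO)co2)cc1OC | intermediate
18 | (1R,2S)-1-(3,4-dimethoxyphenyl)-3-[(triisopropylsilyl)oxy]-2-(4-{[(triisopropylsilyl)oxy]methyl}furan-2-yl)propan-1-ol | COc1ccc([C@H](O)[C@H](CO[Si](C(C)C)(C(C)C)C(C)C)c2cc(CO[Si](C(C)C)(C(C)C)C(C)C)co2)cc1OC | intermediate
19 | trichloroethylene | ClC=C(Cl)Cl | starting material
20 | 2-[(1R,2S)-1-{[(E)-1,2-dichloroethenyl]oxy}-1-(3,4-dimethoxyphenyl)-3-[(triisopropylsilyl)oxy]propan-2-yl]-4-{[(triisopropylsilyl)oxy]methyl}furan | COc1ccc([C@H](O/C(Cl)=C\Cl)[C@H](CO[Si](C(C)C)(C(C)C)C(C)C)c2cc(CO[Si](C(C)C)(C(C)C)C(C)C)co2)cc1OC | intermediate (not isolated)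
21 | 2-[(1R,2S)-1-[(chloroethynyl)oxy]-1-(3,4-dimethoxyphenyl)-3-[(triisopropylsilyl)oxy]propan-2-yl]-4-{[(triisopropylsilyl)oxy]methyl}furan | COc1ccc([C@H](OC#CCl)[C@H](CO[Si](C(C)C)(C(C)C)C(C)C)c2cc(CO[Si](C(C)C)(C(C)C)C(C)C)co2)cc1OC | intermediate (not isolated)
22 | lithium acetylide of 23 (lithium on the terminal alkyne carbon) | COc1ccc([C@H](OC#C[Li])[C@H](CO[Si](C(C)C)(C(C)C)C(C)C)c2cc(CO[Si](C(C)C)(C(C)C)C(C)C)co2)cc1OC | intermediate (not isolated)
23 | 2-[(1R,2S)-1-(3,4-dimethoxyphenyl)-1-(ethynyloxy)-3-[(triisopropylsilyl)oxy]propan-2-yl]-4-{[(triisopropylsilyl)oxy]methyl}furan | COc1ccc([C@H](OC#C)[C@H](CO[Si](C(C)C)(C(C)C)C(C)C)c2cc(CO[Si](C(C)C)(C(C)C)C(C)C)co2)cc1OC | intermediate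
24 | oxepine tautomer: ring B fused to an oxepine whose oxygen bridges C6 and C7 (C2 and C3 as in 26) | COc1ccc([C@@H]2OC3=COC=C(CO[Si](C(C)C)(C(C)C)C(C)C)C=C3[C@H]2CO[Si](C(C)C)(C(C)C)C(C)C)cc1OC | intermediate (not isolated)
25 | arene oxide: 6,7-epoxide of the ring A diene, epoxide face not specified (C2 and C3 as in 26) | COc1ccc([C@@H]2OC3=C(C=C(CO[Si](C(C)C)(C(C)C)C(C)C)C4OC43)[C@H]2CO[Si](C(C)C)(C(C)C)C(C)C)cc1OC | intermediate (not isolated)
26 | (2R,3S)-2-(3,4-dimethoxyphenyl)-3,5-bis{[(triisopropylsilyl)oxy]methyl}-2,3-dihydro-1-benzofuran-7-ol | COc1ccc([C@@H]2Oc3c(O)cc(CO[Si](C(C)C)(C(C)C)C(C)C)cc3[C@H]2CO[Si](C(C)C)(C(C)C)C(C)C)cc1OC | intermediate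
27 | (2R,3S)-2-(3,4-dimethoxyphenyl)-3,5-bis(hydroxymethyl)-2,3-dihydro-1-benzofuran-7-ol | COc1ccc([C@@H]2Oc3c(O)cc(CO)cc3[C@H]2CO)cc1OC | intermediate
28 | (2R,3S)-2-(3,4-dimethoxyphenyl)-7-hydroxy-3-(hydroxymethyl)-2,3-dihydro-1-benzofuran-5-carbaldehyde | COc1ccc([C@@H]2Oc3c(O)cc(C=O)cc3[C@H]2CO)cc1OC | intermediate
29 | malonic acid | OC(=O)CC(=O)O | starting material
30 | 2-{[(2R,3S)-2-(3,4-dimethoxyphenyl)-7-hydroxy-3-(hydroxymethyl)-2,3-dihydro-1-benzofuran-5-yl]methylidene}propanedioic acid | COc1ccc([C@@H]2Oc3c(O)cc(C=C(C(=O)O)C(=O)O)cc3[C@H]2CO)cc1OC | intermediate (not isolated)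
31 | (2E)-3-[(2R,3S)-2-(3,4-dimethoxyphenyl)-7-hydroxy-3-(hydroxymethyl)-2,3-dihydro-1-benzofuran-5-yl]prop-2-enoic acid | COc1ccc([C@@H]2Oc3c(O)cc(/C=C/C(=O)O)cc3[C@H]2CO)cc1OC | target

## Step count and least certain steps

Total step count: 12. Longest linear sequence: 12 steps (1 to 31); all other inputs enter as commercial materials.

**Step 9 (key step).** The most likely failure is loss of the alkynyl ether before ring closure. Trace water can hydrate the gold-activated ynol ether to the acetate, the ether can fragment by a retro-ene path, and the electron-rich benzylic C–O bond can ionise once gold has polarised the alkyne.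
Fallback: give up the de novo construction of ring A; the fallback sets out from 7 and 10 and returns at 31.
- Commercial 5-bromo-2,3-dihydroxybenzaldehyde F1 is protected (MOMCl, i-Pr2NEt) as 5-bromo-2,3-bis(methoxymethoxy)benzaldehyde F2.
- The operations of steps 1 and 2 convert F2 through (±)-1-[5-bromo-2,3-bis(methoxymethoxy)phenyl]-2,2,2-trichloroethan-1-ol F3 into 2-[5-bromo-2,3-bis(methoxymethoxy)phenyl]acetic acid F4.
- Acylation of 7 as in step 3 gives (4R)-4-benzyl-3-{2-[5-bromo-2,3-bis(methoxymethoxy)phenyl]acetyl}-1,3-oxazolidin-2-one F5.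
- The boron aldol of step 4 with 10 gives (4R)-4-benzyl-3-[(2R,3R)-2-[5-bromo-2,3-bis(methoxymethoxy)phenyl]-3-(3,4-dimethoxyphenyl)-3-hydroxypropanoyl]-1,3-oxazolidin-2-one F6.
- LiBH4 gives (1R,2S)-2-[5-bromo-2,3-bis(methoxymethoxy)phenyl]-1-(3,4-dimethoxyphenyl)propane-1,3-diol F7.
- Aqueous HCl in THF removes both acetals and lets the ortho phenol close onto the ionised benzylic carbon; under thermodynamic control this should give trans (2R,3S)-5-bromo-2-(3,4-dimethoxyphenyl)-3-(hydroxymethyl)-2,3-dihydro-1-benzofuran-7-ol F8.
- A Heck reaction of F8 with acrylic acid (Pd(OAc)2, P(o-tol)3, Et3N, DMF, 100 °C) returns to the route at 31.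

**Step 8.** A silyl group may migrate to the secondary potassium alkoxide, the hindered alkoxide may capture dichloroacetylene incompletely, and the ynol ether may decompose on silica (it should be filtered through base-washed alumina and used at once).
Fallback, from 18 to 23 without a potassium alkoxide: formylation (acetic formic anhydride, pyridine) gives (1R,2S)-1-(3,4-dimethoxyphenyl)-3-[(triisopropylsilyl)oxy]-2-(4-{[(triisopropylsilyl)oxy]methyl}furan-2-yl)propyl formate F9. Corey–Fuchs-type dibromoolefination of the formate carbonyl (CBr4, PPh3, CH2Cl2, 0 °C) gives the 2,2-dibromoethenyl ether F10. n-BuLi (2.2 equiv, THF, −78 °C) converts F10 into acetylide 22, and methanol returns to the route at 23.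

**Step 2.** Hydroxide may compete with hydride in opening the very reactive furfuryl dichloroepoxide, leading to an α-hydroxy acid, and the acyl chloride may be over-reduced.
Fallback, from 1 to 6: condensation of 1 with methyl (methylthio)methyl sulfoxide (benzyltrimethylammonium hydroxide, THF, reflux) gives the ketene dithioacetal monoxide 4-bromo-2-[2-(methylsulfanyl)-2-(methylsulfinyl)ethenyl]furan F11. Ethanolic HCl at rt gives ethyl 2-(4-bromofuran-2-yl)acetate F12, and LiOH in THF/H2O returns to the route at 6.

**Step 6.** Oxidative addition at the electron-rich β-bromofuran may be slow, so that protodeboronation of 15 and protodebromination of 14 compete; the free 1,3-diol may also bind palladium.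
Fallback, from 14 to 17: methoxycarbonylation (Pd(OAc)2, Xantphos, CO 1 atm, Et3N, MeOH, 70 °C) gives methyl 5-[(1R,2S)-1-(3,4-dimethoxyphenyl)-1,3-dihydroxypropan-2-yl]furan-3-carboxylate F13, and reduction with i-Bu2AlH (THF, −78 to 0 °C) returns to the route at 17.

**Step 11.** The electron-rich free phenol may undergo oxidative coupling on the MnO2 surface, and the polar triol may be lost by adsorption.
Fallback, from 27 to 28: selective acetylation of the phenoxide (Ac2O, aqueous NaOH, 0 °C) gives (2R,3S)-2-(3,4-dimethoxyphenyl)-3,5-bis(hydroxymethyl)-2,3-dihydro-1-benzofuran-7-yl acetate F14. MnO2 then oxidises the benzylic alcohol to (2R,3S)-2-(3,4-dimethoxyphenyl)-5-formyl-3-(hydroxymethyl)-2,3-dihydro-1-benzofuran-7-yl acetate F15, and K2CO3 in MeOH returns to the route at 28.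

## Further compounds

F1 | step 9 | 5-bromo-2,3-dihydroxybenzaldehyde | O=Cc1cc(Br)cc(O)c1O
F2 | step 9 | 5-bromo-2,3-bis(methoxymethoxy)benzaldehyde | COCOc1cc(Br)cc(C=O)c1OCOC
F3 | step 9 | (±)-1-[5-bromo-2,3-bis(methoxymethoxy)phenyl]-2,2,2-trichloroethan-1-ol | COCOc1cc(Br)cc(C(O)C(Cl)(Cl)Cl)c1OCOC
F4 | step 9 | 2-[5-bromo-2,3-bis(methoxymethoxy)phenyl]acetic acid | COCOc1cc(Br)cc(CC(=O)O)c1OCOC
F5 | step 9 | (4R)-4-benzyl-3-{2-[5-bromo-2,3-bis(methoxymethoxy)phenyl]acetyl}-1,3-oxazolidin-2-one | COCOc1cc(Br)cc(CC(=O)N2[C@H](Cc3ccccc3)COC2=O)c1OCOC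
F6 | step 9 | (4R)-4-benzyl-3-[(2R,3R)-2-[5-bromo-2,3-bis(methoxymethoxy)phenyl]-3-(3,4-dimethoxyphenyl)-3-hydroxypropanoyl]-1,3-oxazolidin-2-one | COc1ccc([C@H](O)[C@H](C(=O)N2[C@H](Cc3ccccc3)COC2=O)c2cc(Br)cc(OCOC)c2OCOC)cc1OC
F7 | step 9 | (1R,2S)-2-[5-bromo-2,3-bis(methoxymethoxy)phenyl]-1-(3,4-dimethoxyphenyl)propane-1,3-diol | COc1ccc([C@H](O)[C@H](CO)c2cc(Br)cc(OCOC)c2OCOC)cc1OC
F8 | step 9 | (2R,3S)-5-bromo-2-(3,4-dimethoxyphenyl)-3-(hydroxymethyl)-2,3-dihydro-1-benzofuran-7-ol | COc1ccc([C@@H]2Oc3c(O)cc(Br)cc3[C@H]2CO)cc1OC
F9 | step 8 | (1R,2S)-1-(3,4-dimethoxyphenyl)-3-[(triisopropylsilyl)oxy]-2-(4-{[(triisopropylsilyl)oxy]methyl}furan-2-yl)propyl formate | COc1ccc([C@H](OC=O)[C@H](CO[Si](C(C)C)(C(C)C)C(C)C)c2cc(CO[Si](C(C)C)(C(C)C)C(C)C)co2)cc1OC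
F10 | step 8 | 2-[(1R,2S)-1-[(2,2-dibromoethenyl)oxy]-1-(3,4-dimethoxyphenyl)-3-[(triisopropylsilyl)oxy]propan-2-yl]-4-{[(triisopropylsilyl)oxy]methyl}furan | COc1ccc([C@H](OC=C(Br)Br)[C@H](CO[Si](C(C)C)(C(C)C)C(C)C)c2cc(CO[Si](C(C)C)(C(C)C)C(C)C)co2)cc1OC
F11 | step 2 | 4-bromo-2-[2-(methylsulfanyl)-2-(methylsulfinyl)ethenyl]furan | CSC(=Cc1cc(Br)co1)S(C)=O
F12 | step 2 | ethyl 2-(4-bromofuran-2-yl)acetate | CCOC(=O)Cc1cc(Br)co1
F13 | step 6 | methyl 5-[(1R,2S)-1-(3,4-dimethoxyphenyl)-1,3-dihydroxypropan-2-yl]furan-3-carboxylate | COc1ccc([C@H](O)[C@H](CO)c2cc(C(=O)OC)co2)cc1OC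
F14 | step 11 | (2R,3S)-2-(3,4-dimethoxyphenyl)-3,5-bis(hydroxymethyl)-2,3-dihydro-1-benzofuran-7-yl acetate | COc1ccc([C@@H]2Oc3c(OC(C)=O)cc(CO)cc3[C@H]2CO)cc1OC
F15 | step 11 | (2R,3S)-2-(3,4-dimethoxyphenyl)-5-formyl-3-(hydroxymethyl)-2,3-dihydro-1-benzofuran-7-yl acetate | COc1ccc([C@@H]2Oc3c(OC(C)=O)cc(C=O)cc3[C@H]2CO)cc1OC
A1 | alternative 1 | 7-(benzyloxy)-5-bromo-1-benzofuran | Brc1cc(OCc2ccccc2)c2occc2c1
A2 | alternative 1 | exo ethyl cyclopropa[b]benzofuran-1-carboxylate from A1 (benzyloxy and bromo retained) | CCOC(=O)[C@@H]1[C@H]2Oc3c(OCc4ccccc4)cc(Br)cc3[C@@H]12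
A3 | alternative 1 | ethyl 2-[trans-7-(benzyloxy)-5-bromo-2-(3,4-dimethoxyphenyl)-2,3-dihydro-1-benzofuran-3-yl]acetate | COc1ccc([C@@H]2Oc3c(OCc4ccccc4)cc(Br)cc3[C@H]2CC(=O)OCC)cc1OC
A4 | alternative 2 | 2-(benzyloxy)-4-bromo-6-[trans-2-(3,4-dimethoxyphenyl)cyclopropyl]phenol | COc1ccc([C@H]2C[C@@H]2c2cc(Br)cc(OCc3ccccc3)c2O)cc1OC
A5 | alternative 2 | trans 3-(acetoxymercuriomethyl)-7-(benzyloxy)-5-bromo-2-(3,4-dimethoxyphenyl)-2,3-dihydrobenzofuran | COc1ccc([C@@H]2Oc3c(OCc4ccccc4)cc(Br)cc3[C@H]2C[Hg]OC(C)=O)cc1OC
A6 | alternative 3 | syn 3-[(tert-butyldimethylsilyl)oxy]-1-(3,4-dimethoxyphenyl)-2-[5-(1,3-dioxolan-2-yl)-2-fluorophenyl]propan-1-ol | COc1ccc([C@H](O)[C@H](CO[Si](C)(C)C(C)(C)C)c2cc(C3OCCO3)ccc2F)cc1OC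
A7 | alternative 3 | trans 7-(pinacolboryl)-5-(1,3-dioxolan-2-yl)-3-{[(tert-butyldimethylsilyl)oxy]methyl}-2-(3,4-dimethoxyphenyl)-2,3-dihydrobenzofuran | COc1ccc([C@@H]2Oc3c(B4OC(C)(C)C(C)(C)O4)cc(C4OCCO4)cc3[C@H]2CO[Si](C)(C)C(C)(C)C)cc1OC
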